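The constants used here were drawn at random within sensible limits, and the outcome is calculated.

Count the turnovers a catalyst makes before the impurity kills it.

    reagent + free catalyst → catalyst intermediate A (k1 = 270 /M/s)
    starting material + catalyst intermediate A ⇌ catalyst intermediate B (K2 = 400 /M, k2 = 140 /M/s)
    catalyst intermediate B → free catalyst + product (k3 = 5.8 /s)
    free catalyst + impurity → spent catalyst (k4 = 6900 /M/s)
    starting material + product ⇌ idle adduct, settled at all times (K5 = 19 /M)

| setting | south-east | east | west |
|---|---|---|---|
| starting material | 0.052 M | 0.052 M | 0.052 M |
| reagent | 1.20 equiv | 1.20 equiv | 1.20 equiv |
| free catalyst | 0.79 mol% (in portions, 3) | 0.79 mol% (in portions, 3) | 0.79 mol% (in portions, 3) |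
| impurity | 0.15 mM | 0.50 mM | 1.5 mM |
| time | 40 s | 40 s | 40 s |
| remark | the portions of free catalyst follow each other after 2.5 s, the first at the start | the portions of free catalyst follow each other after 2.5 s, the first at the start | the portions of free catalyst follow each other after 2.5 s, the first at the start |

- percentages count the starting material that a species holds: one idle adduct counts as two
- product is meant together with its idle adduct
- in an amount of product, one idle adduct counts as one product
- "hardly changes" means that all values lie within two and a half points (for a concentration: within two and a half percent of the largest)
- run time (south-east): 40 s

* amount of product at the end, in percent of the starting material charged for south-east, east, west, in this order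
* how that number moves from the first to the last of them (falls, then rises / rises all the way / falls all the way / hardly changes / rises, then falls)

The flasks share a catalyst charge C of 0.411 mM and differ in the impurity charge Y. West looks hopeless. Its impurity outnumbers the catalyst 3.65 to one, and the constant for impurity on free catalyst is 25.6 times the one for reagent. Yet at the charges, free catalyst in west goes to reagent at 16.8 /s and to impurity at 10.3 /s, so the reagent wins.

I clear this with one quantity. The race constant Q is the impurity concentration at which free catalyst is as likely to die as to be captured by reagent, 270 /M/s times the reagent charge over 6900 /M/s; it comes to 2.44 mM. At impurity concentration y, the odds of capture against death are Q/y, a selectivity factor. The scheme returns catalyst to free catalyst through the release of product, so each capture counts as one product.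

Each death removes one impurity, so y falls from Y to Y − C as the catalyst dies. Summing the odds over those deaths gives product P = Q ln(Y/(Y − C)). West gives 0.781 mM, which is 1.50% of the starting material and 1.90 turnovers per catalyst. East gives 4.21 mM, or 8.09%, and should keep 17.8% of its impurity. In both flasks I hold the reagent at its charge, since P stays far below it. In south-east the impurity falls short of the catalyst by 0.261 mM, so the logarithm has no value and my count stops there.

The forecast says 41%, 7.5% and 1.5%, a row that falls all the way, holding that “the yield is set by how reagent and impurity compete for free catalyst”. My east figure stands above the forecast's.

South-east, east and west give 42.0%, 7.71% and 1.49%, a row that falls all the way. Q is 1.63 times the impurity charge of west and 4.88 times that of east, and west holds 1.49% against my 1.50%, with spent catalyst at 100% after 40.0 s. East, the second flask for Q, holds 7.71% against my 8.09%, with spent catalyst at 99.4% and impurity at 18.3% of its charge after 40.0 s.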